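**Plan**

- Retrosynthesis: cut the two C2–OH bonds (ketone-directed C–H oxygenation), then the two C3–acetyl bonds (Friedel–Crafts), then the two C6–OCH3 bonds together with the aromatic unsaturation of both rings (iodine in methanol), and last the C1–C1' bond (oxidative enolate coupling). This leads back to the methyl enol ether of 2-methylcyclohexane-1,3-dione.
- Enabling feature: in each ring C4(O)–C5(CH3)–C6(O) is a 2-methylcyclohexane-1,3-dione unit and C1 is its alpha-prime carbon. The crowded C1–C1' bond can therefore be made between two sp3 carbons before either ring is flat.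
- Forward: no ring is closed. Two molecules of the bought six-membered ring are joined at C1–C1' (step 2), aromatised together (step 3), then acetylated and hydroxylated once on each ring (steps 4 and 5).
- Stereochemistry: the target has no stereocentre. The two sp3 centres made in the coupling are uncontrolled and are erased on aromatisation.
- Positions are numbered as in the target throughout: C1 biaryl carbon, C2 OH, C3 acetyl, C4 OCH3, C5 CH3, C6 OCH3.

Key step: step 3

Remark: the oxidative coupling of step 2 is expected to give the meso and the racemic diastereomer of the dimer. Both are carried on under one number with the meso form drawn; the racemic form is COC1=C(C)C(=O)[C@H](CC1)[C@H]1CCC(OC)=C(C)C1=O and its mirror image.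

Remark: the target is specified without a configuration at the tetra-ortho-substituted biaryl axis, so the axis is expected to form as the racemate and no control is attempted.

**Route**

Step 1
Reactants: 1 2-methylcyclohexane-1,3-dione; 2 trimethyl orthoformate
Product: 3 3-methoxy-2-methylcyclohex-2-en-1-one
Conditions: HC(OMe)3 (1.5 equiv), TsOH·H2O (2 mol%), MeOH, 50 °C; then NaHCO3
Reagents that add atoms: trimethyl orthoformate (2), COC(OC)OC; methanol, CO
Why: Acid-catalysed enol ether formation (vinylogous esterification) of a cyclic 1,3-dione; the dione is symmetrical, so only one enol ether can form, and the orthoester consumes the water.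

Step 2
Reactants: 3 3-methoxy-2-methylcyclohex-2-en-1-one; 3 3-methoxy-2-methylcyclohex-2-en-1-one (second molecule, the step is a homodimerisation)
Product: 5 6,6'-bi(3-methoxy-2-methylcyclohex-2-en-1-one) (meso form drawn; the racemic diastereomer is carried along), via lithium dienolate 4 (not isolated)
Conditions: LiN(iPr)2 (1.05 equiv per 3), THF, −78 °C; then anhydrous CuCl2 (1.1 equiv per 3), DMF, −78 → 0 °C
Reagents that add atoms: none
Why: Kinetic deprotonation of a vinylogous ester by a lithium amide occurs at the alpha-prime carbon (Stork–Danheiser regiochemistry), and one-electron oxidation of that enolate by CuCl2 (divalent copper) gives an alpha-keto radical; two such units combine to form C1–C1' and one molecule of 5 from two molecules of 3, an oxidative enolate homocoupling of the Saegusa type, and the two new stereocentres form without control, which is harmless because step 3 erases them.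

Step 3
Reactants: 5 6,6'-bi(3-methoxy-2-methylcyclohex-2-en-1-one); 2 trimethyl orthoformate
Product: 7 2,2',4,4'-tetramethoxy-3,3'-dimethyl-1,1'-biphenyl, via bis(dienol methyl ether) 6 (not isolated)
Conditions: I2 (2.1 equiv), HC(OMe)3 (2.5 equiv), MeOH, 25 °C then reflux; aq. Na2S2O3
Reagents that add atoms: methanol, CO; trimethyl orthoformate (2), COC(OC)OC
Why: HI released from iodine and methanol catalyses exchange of each vinylogous-ester carbonyl for a methoxy group through the ketal, which makes the C6–O and C6'–O bonds and gives the bis(dienol ether) 6; the orthoformate removes the water that would otherwise leave a phenol or let the 1,4-diketone close to a furan. Iodine then attacks each electron-rich diene and loss of HI supplies the third double bond (the hydrogens lost overall are one each from C2 and C3), so one I2 per ring is enough because the vinylogous ester is one oxidation level below the arene, and aromatisation makes the sequence irreversible. The closest known reaction type is the iodine–methanol aromatisation of cyclohexenones to anisoles and of cyclohexane-1,3-dione enol ethers to resorcinol dimethyl ethers. No ring is closed and no stereocentre is made: the two sp3 stereocentres of 5 become sp2 carbons, so both diastereomers converge, and the four ortho groups clash only once the rings flatten, after the C1–C1' bond already exists. The step needs complete dehydrogenation without iodination of the electron-rich product and without regiochemical ambiguity; about one equivalent of iodine per ring, together with the HI present (which reverses aryl iodination), secures the first, and the oxygen atoms already fixed at C4 and C6 secure the second, since either carbonyl/enol-ether tautomer leads to the same arene.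

Step 4
Reactants: 7 2,2',4,4'-tetramethoxy-3,3'-dimethyl-1,1'-biphenyl; 8 acetyl chloride
Product: 9 1,1'-(2,2',4,4'-tetramethoxy-3,3'-dimethyl-[1,1'-biphenyl]-5,5'-diyl)di(ethan-1-one) (acetyl at C3 and C3' in target numbering)
Conditions: AcCl (2.6 equiv), SnCl4 (2.6 equiv), CH2Cl2, −10 → 0 °C; then ice/1 M HCl
Reagents that add atoms: acetyl chloride (8), CC(Cl)=O
Why: Friedel–Crafts acylation goes to C3, which is ortho to the C4 methoxy group and para to the C6 methoxy group, whereas C2 is meta to both; the first acetyl group deactivates only its own ring, so each ring reacts once, and SnCl4 at or below 0 °C should spare the aryl methyl ethers.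

Step 5
Reactants: 9 1,1'-(2,2',4,4'-tetramethoxy-3,3'-dimethyl-[1,1'-biphenyl]-5,5'-diyl)di(ethan-1-one)
Product: 11 contortin, 1,1'-(2,2'-dihydroxy-4,4',6,6'-tetramethoxy-5,5'-dimethyl-[1,1'-biphenyl]-3,3'-diyl)di(ethan-1-one), via bis(trifluoroacetate) 10 (not isolated)
Conditions: Pd(OAc)2 (10 mol%), K2S2O8 (3 equiv), CF3CO2H with 10 vol% (CF3CO)2O, 50 °C; then H2O/NaHCO3, 25 °C
Reagents that add atoms: trifluoroacetic acid, OC(=O)C(F)(F)F
Why: Ketone-directed palladium-catalysed ortho C–H oxygenation: the acetyl oxygen guides electrophilic divalent palladium to C2–H, the only C–H ortho to the carbonyl (C4 carries OCH3), persulfate oxidises the palladacycle to a tetravalent palladium trifluoroacetate, and C–O reductive elimination gives the aryl trifluoroacetate, which resists further oxidation and is hydrolysed on work-up to the hydrogen-bonded phenol.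

**Compound list**

1 | 2-methylcyclohexane-1,3-dione | CC1C(=O)CCCC1=O | starting material
2 | trimethyl orthoformate | COC(OC)OC | starting material
3 | 3-methoxy-2-methylcyclohex-2-en-1-one | COC1=C(C)C(=O)CCC1 | intermediate
4 | lithium 5-methoxy-6-methylcyclohexa-1,5-dien-1-olate (alpha-prime enolate of 3; two of these combine to one molecule of 5) | [Li+].[O-]C1=CCCC(OC)=C1C | intermediate (not isolated)
5 | (6R,6'S)-6,6'-bi(3-methoxy-2-methylcyclohex-2-en-1-one), meso form drawn, carried together with the racemic 6R*,6'R* form | COC1=C(C)C(=O)[C@H](CC1)[C@@H]1CCC(OC)=C(C)C1=O | intermediate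
6 | 2,2',4,4'-tetramethoxy-3,3'-dimethyl-1,1'-bi(cyclohexa-1,3-diene) | COC1=C(C)C(OC)=C(CC1)C1=C(OC)C(C)=C(OC)CC1 | intermediate (not isolated)
7 | 2,2',4,4'-tetramethoxy-3,3'-dimethyl-1,1'-biphenyl | COc1ccc(-c2ccc(OC)c(C)c2OC)c(OC)c1C | intermediate
8 | acetyl chloride | CC(Cl)=O | starting material
9 | 1,1'-(2,2',4,4'-tetramethoxy-3,3'-dimethyl-[1,1'-biphenyl]-5,5'-diyl)di(ethan-1-one) | COc1c(C)c(OC)c(-c2cc(C(C)=O)c(OC)c(C)c2OC)cc1C(C)=O | intermediate
10 | 3,3'-diacetyl-4,4',6,6'-tetramethoxy-5,5'-dimethyl-[1,1'-biphenyl]-2,2'-diyl bis(trifluoroacetate) | COc1c(C)c(OC)c(-c2c(OC(=O)C(F)(F)F)c(C(C)=O)c(OC)c(C)c2OC)c(OC(=O)C(F)(F)F)c1C(C)=O | intermediate (not isolated)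
11 | contortin, 1,1'-(2,2'-dihydroxy-4,4',6,6'-tetramethoxy-5,5'-dimethyl-[1,1'-biphenyl]-3,3'-diyl)di(ethan-1-one) | COc1c(C)c(OC)c(-c2c(O)c(C(C)=O)c(OC)c(C)c2OC)c(O)c1C(C)=O | target

**Step count**

Total steps: 5. Longest linear sequence: 5 steps (from 1).

**Steps most likely to fail**

Step 5. Cyclopalladation at C2 may be slow because that position is wedged between the acetyl group and the twisted neighbouring ring. One-electron oxidation of the electron-rich rings by persulfate in acid may then outrun the directed oxygenation. The fallback replaces the weakly binding ketone by a nitrogen directing group and sets out from 9. Condensation with NH2OH·HCl and NaOAc in EtOH should give the (E,E)-dioxime F1, and stirring in AcOH/Ac2O its bis(O-acetyl oxime) F2. Pd(OAc)2 (cat.) with PhI(OAc)2 in AcOH/Ac2O at 100 °C, an oxime-nitrogen-directed C–H acetoxylation through a five-membered palladacycle, should then give the C2,C2'-diacetoxy bis(O-acetyl oxime) F3. NaHSO3 in aqueous EtOH at 80 °C would unmask both ketones to contortin diacetate F4 before any phenoxide exists, an order chosen to avoid closure to a 1,2-benzisoxazole. K2CO3 in MeOH would finally cleave the aryl acetates, and the sequence comes back to the route at 11.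

Step 3. The hot acidic medium may cyclodehydrate the 1,4-diketone (Paal–Knorr closure to a furan, leading to a dibenzofuran). Exchange of the carbonyl oxygen for methoxy may also lag behind dehydrogenation and leave phenolic product, or the product arene may be iodinated. The fallback sets out from 5 and separates dehydrogenation from ether formation under non-acidic conditions; the carbonyl oxygen is kept and methylated instead of being exchanged. LiN(iPr)2 (2.2 equiv) with Me3SiCl in THF at −78 °C should give the bis(trimethylsilyl dienol ether) F5. DDQ (2.2 equiv) in CH2Cl2 at 25 °C should dehydrogenate both silyloxydienes to the bis(aryl trimethylsilyl ether) F6, and dilute HCl on work-up would give 4,4'-dimethoxy-3,3'-dimethyl-[1,1'-biphenyl]-2,2'-diol F7. MeI and K2CO3 in acetone would then methylate both phenols, and the sequence comes back to the route at 7.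

Step 2. Chlorine transfer from CuCl2 to the enolate, over-oxidation of the product, or proton transfer from the more acidic dimer to unreacted enolate may compete with radical dimerisation. The fallback sets out from 3 and couples a neutral, isolable enol derivative instead of the lithium enolate. LiN(iPr)2 and Me3SiCl in THF at −78 °C should give trimethyl[(5-methoxy-6-methylcyclohexa-1,5-dien-1-yl)oxy]silane F8. Ag2O in DMSO at 65 °C, the oxidative homocoupling of silyl enol ethers to 1,4-diketones, should then join two molecules at the alpha-prime carbon, and the sequence comes back to the route at 5.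

**Further compounds**

F1 | step 5 | (1E,1'E)-1,1'-(2,2',4,4'-tetramethoxy-3,3'-dimethyl-[1,1'-biphenyl]-5,5'-diyl)di(ethan-1-one) dioxime | COc1c(C)c(OC)c(-c2cc(/C(C)=N/O)c(OC)c(C)c2OC)cc1/C(C)=N/O
F2 | step 5 | bis(O-acetyl oxime) of 9, (E,E) | COc1c(C)c(OC)c(-c2cc(/C(C)=N/OC(C)=O)c(OC)c(C)c2OC)cc1/C(C)=N/OC(C)=O
F3 | step 5 | 5,5'-bis[(1E)-1-(acetoxyimino)ethyl]-2,2',4,4'-tetramethoxy-3,3'-dimethyl-[1,1'-biphenyl]-6,6'-diyl diacetate | COc1c(C)c(OC)c(-c2c(OC(C)=O)c(/C(C)=N/OC(C)=O)c(OC)c(C)c2OC)c(OC(C)=O)c1/C(C)=N/OC(C)=O
F4 | step 5 | contortin diacetate, 3,3'-diacetyl-4,4',6,6'-tetramethoxy-5,5'-dimethyl-[1,1'-biphenyl]-2,2'-diyl diacetate | COc1c(C)c(OC)c(-c2c(OC(C)=O)c(C(C)=O)c(OC)c(C)c2OC)c(OC(C)=O)c1C(C)=O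
F5 | step 3 | 4,4'-dimethoxy-3,3'-dimethyl-2,2'-bis(trimethylsilyloxy)-1,1'-bi(cyclohexa-1,3-diene) | COC1=C(C)C(O[Si](C)(C)C)=C(CC1)C1=C(O[Si](C)(C)C)C(C)=C(OC)CC1
F6 | step 3 | 4,4'-dimethoxy-3,3'-dimethyl-2,2'-bis(trimethylsilyloxy)-1,1'-biphenyl | COc1ccc(-c2ccc(OC)c(C)c2O[Si](C)(C)C)c(O[Si](C)(C)C)c1C
F7 | step 3 | 4,4'-dimethoxy-3,3'-dimethyl-[1,1'-biphenyl]-2,2'-diol | COc1ccc(-c2ccc(OC)c(C)c2O)c(O)c1C
F8 | step 2 | trimethyl[(5-methoxy-6-methylcyclohexa-1,5-dien-1-yl)oxy]silane | COC1=C(C)C(O[Si](C)(C)C)=CCC1
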